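Ring A is disconnected at its C1–C2 bond (the carbon bearing the depside carbonyl to the carbon bearing heptyl), not at the hindered ester. Ring A carries oxygen at C4 and C6, heptyl at C2 and the acyl carbon at C1, the imprint of a folded tetraketide. One base-mediated aldol condensation of an open-chain 3,5,7-trioxotetradecanoate should therefore close and aromatize ring A with every substituent in place. The precursor 17 is that triketo acid already esterified to the C4 oxygen of ring B (tert-butyl 4-hydroxy-2-methoxy-6-pentylbenzoate), assembled by phenol capture of an acylketene released from a diketo-dioxinone.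

Key step: step 11

Numbering: ring A is the heptyl-bearing ring (C1 depside carbonyl, C2 heptyl, C4 OMe, C6 OH) and ring B the pentyl-bearing ring; the open chain of 17 is numbered from the ester carbonyl (C1) to the chain end (C14).
Remark: the target is achiral; in 17 the C4 and C6 methylenes, each between two ketones, are at least as acidic as C2, so the folding relies on C2 being the only carbon with a six-membered aldol available, not on it being the most acidic site.

Step 1
Reactants: 1 octanoyl chloride
Product: 2 N-methoxy-N-methyloctanamide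
Conditions: MeNHOMe·HCl, K2CO3, EtOAc/H2O, 0 °C to rt
Reagents that add atoms: N,O-dimethylhydroxylamine hydrochloride, CNOC.Cl
Why: Acid chlorides acylate N,O-dimethylhydroxylamine cleanly under biphasic Schotten–Baumann conditions, giving the Weinreb amide needed as a mono-acylating partner in step 3.

Step 2
Reactants: 3 2,2,6-trimethyl-4H-1,3-dioxin-4-one
Product: 5 2,2-dimethyl-6-(2-oxopropyl)-4H-1,3-dioxin-4-one, via lithium dienolate 4 (not isolated)
Conditions: LiN(SiMe3)2, THF, −78 °C; then AcCl (0.5 equiv per dienolate), −78 °C; aq. NH4Cl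
Reagents that add atoms: acetyl chloride, CC(=O)Cl
Why: Kinetic γ-deprotonation of the vinylogous ester gives a dienolate that is C-acylated at the exocyclic carbon (vinylogous Claisen acylation); two equivalents of dienolate are used because the more acidic β-keto product consumes one.

Step 3
Reactants: 5 2,2-dimethyl-6-(2-oxopropyl)-4H-1,3-dioxin-4-one; 2 N-methoxy-N-methyloctanamide
Product: 7 6-(2,4-dioxoundecyl)-2,2-dimethyl-4H-1,3-dioxin-4-one, via dilithium dianion 6 (not isolated)
Conditions: LiN(iPr)2 (2.2 equiv), THF, −78 °C; then 2, −78 to −20 °C; aq. NH4Cl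
Reagents that add atoms: none
Why: In the β-dicarbonyl dianion the terminal, last-formed carbanion is the more nucleophilic site and attacks the Weinreb amide in a crossed Claisen acylation, the N-methoxy-N-methyl group preventing a second addition.

Step 4
Reactants: 8 olivetol (5-pentylbenzene-1,3-diol)
Product: 10 2,4-dihydroxy-6-pentylbenzaldehyde, via aryl iminium chloride 9 (not isolated)
Conditions: POCl3, DMF, 0 °C to rt; then H2O, 50 °C
Reagents that add atoms: N,N-dimethylformamide, CN(C)C=O; water, O
Why: Vilsmeier–Haack formylation of the electron-rich resorcinol should occur para to one hydroxyl and ortho to the other, the position between the two hydroxyls being more crowded, and aqueous hydrolysis of the iminium salt releases the aldehyde.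

Step 5
Reactants: 10 2,4-dihydroxy-6-pentylbenzaldehyde
Product: 11 4-(benzyloxy)-2-hydroxy-6-pentylbenzaldehyde
Conditions: BnBr (1.05 equiv), KHCO3, MeCN, 60 °C
Reagents that add atoms: benzyl bromide, BrCc1ccccc1
Why: Williamson etherification with a bicarbonate base ionizes only the C4 hydroxyl, which is para to the formyl group and not held in the hydrogen bond that deactivates the C2 hydroxyl.

Step 6
Reactants: 11 4-(benzyloxy)-2-hydroxy-6-pentylbenzaldehyde
Product: 12 4-(benzyloxy)-2-methoxy-6-pentylbenzaldehyde
Conditions: MeI, K2CO3, DMF, 40 °C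
Reagents that add atoms: iodomethane, CI
Why: With the C4 oxygen blocked, the chelated C2 hydroxyl is O-methylated under more forcing Williamson conditions (carbonate in a dipolar aprotic solvent).

Step 7
Reactants: 12 4-(benzyloxy)-2-methoxy-6-pentylbenzaldehyde
Product: 13 4-(benzyloxy)-2-methoxy-6-pentylbenzoic acid
Conditions: NaClO2, NaH2PO4, 2-methyl-2-butene, t-BuOH/THF/H2O, 0 °C to rt
Reagents that add atoms: sodium chlorite, [Na+].[O-]Cl=O
Why: Pinnick oxidation converts hindered aromatic aldehydes to acids without touching the benzyl ether, and the alkene scavenger removes HOCl before it can chlorinate the electron-rich ring.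

Step 8
Reactants: 13 4-(benzyloxy)-2-methoxy-6-pentylbenzoic acid
Product: 14 tert-butyl 4-(benzyloxy)-2-methoxy-6-pentylbenzoate
Conditions: Me2NCH(Ot-Bu)2, toluene, 80 °C
Reagents that add atoms: N,N-dimethylformamide di-tert-butyl acetal, CN(C)C(OC(C)(C)C)OC(C)(C)C
Why: The formamide acetal transfers a tert-butyl group to the carboxylate oxygen (O-alkylation through an ion pair), so the two ortho substituents that would block attack at the carbonyl carbon do not interfere.

Step 9
Reactants: 14 tert-butyl 4-(benzyloxy)-2-methoxy-6-pentylbenzoate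
Product: 15 tert-butyl 4-hydroxy-2-methoxy-6-pentylbenzoate
Conditions: H2 (1 atm), Pd/C, EtOAc, rt
Reagents that add atoms: none
Why: Catalytic hydrogenolysis cleaves the benzyl aryl ether selectively and leaves the tert-butyl ester, the methyl ether and the arene untouched.

Step 10
Reactants: 7 6-(2,4-dioxoundecyl)-2,2-dimethyl-4H-1,3-dioxin-4-one; 15 tert-butyl 4-hydroxy-2-methoxy-6-pentylbenzoate
Product: 17 tert-butyl 2-methoxy-6-pentyl-4-[(3,5,7-trioxotetradecanoyl)oxy]benzoate, via acylketene 16 (not isolated)
Conditions: toluene, 110 °C, 7 (1.5 equiv) added slowly to concentrated 15, N2 sweep; crude 17 used directly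
Reagents that add atoms: none
Why: Thermal retro-hetero-Diels–Alder fragmentation of the dioxinone releases acetone and an acylketene, to which the phenol adds to form the aryl ester, so no coupling at a hindered carbonyl is ever required.

Step 11
Reactants: 17 tert-butyl 2-methoxy-6-pentyl-4-[(3,5,7-trioxotetradecanoyl)oxy]benzoate
Product: 19 tert-butyl 4-[(2-heptyl-4,6-dihydroxybenzoyl)oxy]-2-methoxy-6-pentylbenzoate, via aldol carbinol 18 (not isolated)
Conditions: Et3N, CH2Cl2, 0 °C to rt; pH 5 buffer work-up
Reagents that add atoms: none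
Why: Et3N reversibly ionizes the 1,3-dicarbonyl units of 17, and the enolate spanning C1–C3, whose carbon C2 is made more acidic by the aryloxy ester, adds to the C7 ketone to give carbinol 18, which loses water (E1cB) and tautomerizes at C3 and C5 to the aromatic resorcylate. The closest known reaction is the amine- or carbonate-promoted aldol aromatization of 3,5,7-triketo alkyl esters to 6-alkyl-2,4-dihydroxybenzoates. Ring A closes in a 6-(enolendo)-exo-trig mode, forming the chain C2–C7 bond, which is C1–C2 of ring A. No stereocentre remains, because the two centres of 18 are erased on aromatization. The selectivity needed is attack of C2 on C7 ahead of Claisen closure of C6 onto C1 or lactonization of the C5 enol oxygen onto C1, both of which would expel the ring B phenoxide; C4 has no six-membered option, the ketone C7 is a better electrophile than the enolized ester carbon C1, and a weak amine base in an aprotic, non-nucleophilic solvent at low temperature spares the aryl ester. Aromatization makes the desired channel irreversible.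

Step 12
Reactants: 19 tert-butyl 4-[(2-heptyl-4,6-dihydroxybenzoyl)oxy]-2-methoxy-6-pentylbenzoate
Product: 20 tert-butyl 4-[(2-heptyl-6-hydroxy-4-methoxybenzoyl)oxy]-2-methoxy-6-pentylbenzoate
Conditions: MeI (1.05 equiv), K2CO3, acetone, rt
Reagents that add atoms: iodomethane, CI
Why: Williamson methylation with about one equivalent of MeI should discriminate the free C4 hydroxyl of ring A, para to the carbonyl, from the C6 hydroxyl, which is locked in a hydrogen bond to the depside carbonyl.

Step 13
Reactants: 20 tert-butyl 4-[(2-heptyl-6-hydroxy-4-methoxybenzoyl)oxy]-2-methoxy-6-pentylbenzoate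
Product: 21 4-[(2-heptyl-6-hydroxy-4-methoxybenzoyl)oxy]-2-methoxy-6-pentylbenzoic acid
Conditions: CF3CO2H, CH2Cl2, 0 °C to rt
Reagents that add atoms: none
Why: Acidolysis of the tert-butyl ester proceeds by alkyl–oxygen cleavage with loss of isobutene, a pathway unavailable to the aryl ester and the methyl ethers, so the depside linkage should survive.

Compound list
1 | octanoyl chloride | CCCCCCCC(=O)Cl | starting material
2 | N-methoxy-N-methyloctanamide | CCCCCCCC(=O)N(C)OC | intermediate
3 | 2,2,6-trimethyl-4H-1,3-dioxin-4-one | CC1=CC(=O)OC(C)(C)O1 | starting material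
4 | lithium 2,2-dimethyl-6-methylidene-6H-1,3-dioxin-4-olate (lithium dienolate of 3) | [Li+].C=C1C=C([O-])OC(C)(C)O1 | intermediate
5 | 2,2-dimethyl-6-(2-oxopropyl)-4H-1,3-dioxin-4-one | CC(=O)CC1=CC(=O)OC(C)(C)O1 | intermediate
6 | dilithium bis-enolate (dianion) of 5 | [Li+].[Li+].C=C([O-])C=C1C=C([O-])OC(C)(C)O1 | intermediate
7 | 6-(2,4-dioxoundecyl)-2,2-dimethyl-4H-1,3-dioxin-4-one | CCCCCCCC(=O)CC(=O)CC1=CC(=O)OC(C)(C)O1 | intermediate
8 | olivetol (5-pentylbenzene-1,3-diol) | CCCCCc1cc(O)cc(O)c1 | starting material
9 | N-[(2,4-dihydroxy-6-pentylphenyl)methylidene]-N-methylmethanaminium chloride | CCCCCc1cc(O)cc(O)c1C=[N+](C)C.[Cl-] | intermediate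
10 | 2,4-dihydroxy-6-pentylbenzaldehyde | CCCCCc1cc(O)cc(O)c1C=O | intermediate
11 | 4-(benzyloxy)-2-hydroxy-6-pentylbenzaldehyde | CCCCCc1cc(OCc2ccccc2)cc(O)c1C=O | intermediate
12 | 4-(benzyloxy)-2-methoxy-6-pentylbenzaldehyde | CCCCCc1cc(OCc2ccccc2)cc(OC)c1C=O | intermediate
13 | 4-(benzyloxy)-2-methoxy-6-pentylbenzoic acid | CCCCCc1cc(OCc2ccccc2)cc(OC)c1C(=O)O | intermediate
14 | tert-butyl 4-(benzyloxy)-2-methoxy-6-pentylbenzoate | CCCCCc1cc(OCc2ccccc2)cc(OC)c1C(=O)OC(C)(C)C | intermediate
15 | tert-butyl 4-hydroxy-2-methoxy-6-pentylbenzoate | CCCCCc1cc(O)cc(OC)c1C(=O)OC(C)(C)C | intermediate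
16 | tetradec-1-ene-1,3,5,7-tetrone (acylketene) | CCCCCCCC(=O)CC(=O)CC(=O)C=C=O | intermediate
17 | tert-butyl 2-methoxy-6-pentyl-4-[(3,5,7-trioxotetradecanoyl)oxy]benzoate | CCCCCCCC(=O)CC(=O)CC(=O)CC(=O)Oc1cc(CCCCC)c(C(=O)OC(C)(C)C)c(OC)c1 | intermediate
18 | tert-butyl 4-[(2-heptyl-2-hydroxy-4,6-dioxocyclohexane-1-carbonyl)oxy]-2-methoxy-6-pentylbenzoate (mixture of diastereomers and enol forms) | CCCCCCCC1(O)CC(=O)CC(=O)C1C(=O)Oc1cc(CCCCC)c(C(=O)OC(C)(C)C)c(OC)c1 | intermediate
19 | tert-butyl 4-[(2-heptyl-4,6-dihydroxybenzoyl)oxy]-2-methoxy-6-pentylbenzoate | CCCCCCCc1cc(O)cc(O)c1C(=O)Oc1cc(CCCCC)c(C(=O)OC(C)(C)C)c(OC)c1 | intermediate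
20 | tert-butyl 4-[(2-heptyl-6-hydroxy-4-methoxybenzoyl)oxy]-2-methoxy-6-pentylbenzoate | CCCCCCCc1cc(OC)cc(O)c1C(=O)Oc1cc(CCCCC)c(C(=O)OC(C)(C)C)c(OC)c1 | intermediate
21 | 4-[(2-heptyl-6-hydroxy-4-methoxybenzoyl)oxy]-2-methoxy-6-pentylbenzoic acid | CCCCCCCc1cc(OC)cc(O)c1C(=O)Oc1cc(CCCCC)c(C(=O)O)c(OC)c1 | target

Total step count: 13. Longest linear sequence: 10 steps (olivetol 8 to target 21, steps 4–13).

Steps most likely to fail

Step 11. The folding may be diverted before the C2–C7 aldol is complete. The ring B phenoxide is a fair leaving group, so lactonization of the C5 enol oxygen onto C1, Claisen closure from C6, or base-induced elimination back to the acylketene can cleave the aryl ester. The fallback sets out from 7 and comes back at 20; it aromatizes first and acylates afterwards without a hindered acid chloride. Treating 7 itself with Et3N in CH2Cl2 should fold the diketo-dioxinone, with the dioxinone acting as the ester, to 5-heptyl-7-hydroxy-2,2-dimethyl-4H-1,3-benzodioxin-4-one F1. MeI and K2CO3 in acetone should methylate its only hydroxyl to give 5-heptyl-7-methoxy-2,2-dimethyl-4H-1,3-benzodioxin-4-one F2. Irradiation of F2 at about 300 nm in CH2Cl2 in the presence of phenol 15 should expel acetone and generate the ortho-quinone ketene 5-heptyl-3-methoxy-6-(oxomethylidene)cyclohexa-2,4-dien-1-one F3. Phenol 15 should trap F3 at oxygen to deliver 20.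

Step 10. Capture of the acylketene by the weakly nucleophilic phenol may lose to intramolecular capture by the C5 enol oxygen (4-hydroxy-2-pyrone formation) or to ketene dimerization. The fallback sets out from 7 and comes back at 20; it uses a primary alcohol as the trap and forms the depside bond by a classical condensation. Thermolysis of 7 with benzyl alcohol in toluene at 110 °C should give benzyl 3,5,7-trioxotetradecanoate F4 through acylketene 16. Et3N in CH2Cl2 should fold F4 to benzyl 2-heptyl-4,6-dihydroxybenzoate F5. MeI and K2CO3 in acetone should give benzyl 2-heptyl-6-hydroxy-4-methoxybenzoate F6, and hydrogenolysis (H2, Pd/C, EtOAc) should give 2-heptyl-6-hydroxy-4-methoxybenzoic acid F7. Condensation of F7 with phenol 15 using N,N'-dicyclohexylcarbodiimide in toluene, where activation occurs at the carboxylate oxygen and the ortho hydroxyl assists acyl transfer, should give 20.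

Step 3. The dianion acylation may stall through proton transfer from the more acidic product to unreacted dianion, or be eroded by O-acylation. The fallback sets out from 3 and comes back at 7; it builds the second ketone by a magnesium-directed C-acylation of a β-keto ester instead of a dianion. Acylation of lithium dienolate 4 (from 3) with allyl 3-chloro-3-oxopropanoate should give allyl 4-(2,2-dimethyl-4-oxo-4H-1,3-dioxin-6-yl)-3-oxobutanoate F8. C-Acylation of F8 with octanoyl chloride 1 and MgCl2/pyridine in CH2Cl2 should give allyl 2-[(2,2-dimethyl-4-oxo-4H-1,3-dioxin-6-yl)acetyl]-3-oxodecanoate F9. Pd(PPh3)4 and morpholine in THF should remove the allyl group to give 2-[(2,2-dimethyl-4-oxo-4H-1,3-dioxin-6-yl)acetyl]-3-oxodecanoic acid F10, which should lose CO2 spontaneously to give 7.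

Further compounds
F1 | step 11 | 5-heptyl-7-hydroxy-2,2-dimethyl-4H-1,3-benzodioxin-4-one | CCCCCCCc1cc(O)cc2c1C(=O)OC(C)(C)O2
F2 | step 11 | 5-heptyl-7-methoxy-2,2-dimethyl-4H-1,3-benzodioxin-4-one | CCCCCCCc1cc(OC)cc2c1C(=O)OC(C)(C)O2
F3 | step 11 | 5-heptyl-3-methoxy-6-(oxomethylidene)cyclohexa-2,4-dien-1-one | CCCCCCCC1=CC(OC)=CC(=O)C1=C=O
F4 | step 10 | benzyl 3,5,7-trioxotetradecanoate | CCCCCCCC(=O)CC(=O)CC(=O)CC(=O)OCc1ccccc1
F5 | step 10 | benzyl 2-heptyl-4,6-dihydroxybenzoate | CCCCCCCc1cc(O)cc(O)c1C(=O)OCc1ccccc1
F6 | step 10 | benzyl 2-heptyl-6-hydroxy-4-methoxybenzoate | CCCCCCCc1cc(OC)cc(O)c1C(=O)OCc1ccccc1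
F7 | step 10 | 2-heptyl-6-hydroxy-4-methoxybenzoic acid | CCCCCCCc1cc(OC)cc(O)c1C(=O)O
F8 | step 3 | allyl 4-(2,2-dimethyl-4-oxo-4H-1,3-dioxin-6-yl)-3-oxobutanoate | C=CCOC(=O)CC(=O)CC1=CC(=O)OC(C)(C)O1
F9 | step 3 | allyl 2-[(2,2-dimethyl-4-oxo-4H-1,3-dioxin-6-yl)acetyl]-3-oxodecanoate | CCCCCCCC(=O)C(C(=O)OCC=C)C(=O)CC1=CC(=O)OC(C)(C)O1
F10 | step 3 | 2-[(2,2-dimethyl-4-oxo-4H-1,3-dioxin-6-yl)acetyl]-3-oxodecanoic acid | CCCCCCCC(=O)C(C(=O)O)C(=O)CC1=CC(=O)OC(C)(C)O1
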